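**Overview**
1. Cuts: first the O7–CH2 bond of the prenyl ether. Then the C3–C1' bond between the pyranone and the anisyl ring, read backwards as a 1,2-shift to the C2–C1' bond of a flavanone. Then O1–C2 (oxa-Michael), Cα=Cβ of a chalcone (aldol), and the aryl–acetyl bond on 2-methoxyresorcinol.
2. Enabling feature: the 4-methoxyphenyl ring (ring B) is bonded to C3 of the chromen-4-one, the carbon beside C4=O, while C2, the carbon bonded to O1, carries only H. O1 can carry a positive charge at C2 and the para-methoxy group makes ring B a willing migrating group, so the 3-aryl skeleton lies one aryl shift away from the easily built 2-aryl isomer.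
3. Forward order: rings A and B arrive ready-made. Ring A is acetylated and O7 is masked as a benzyl ether, ring B is joined by aldol condensation, and the pyranone ring (ring C) closes by O1–C2 bond formation. Iodine(III) then moves ring B from C2 to C3 on the closed heterocycle.
4. End game: debenzylation and O-prenylation come last, which keeps the oxidisable trisubstituted alkene out of the iodine(III) step.
5. Stereochemistry: none has to be set, since the target has no stereocentre and its side-chain alkene ends in two methyl groups. The flavanone is made racemic and its C2 centre is flattened in the key step.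

Key step: step 5

Remark: the target SMILES holds no stereocentre and no stereogenic double bond, so the compound is achiral and the call for a single enantiomer is met by the constitution alone.

Step 1
Reactants: 1 2-methoxyresorcinol
Product: 3 2,4-dihydroxy-3-methoxyacetophenone, via ketiminium chloride 2 (not isolated)
Conditions: MeCN, ZnCl2, HCl (g), Et2O, 0 °C to rt; then H2O, reflux
Reagents that add atoms: acetonitrile CC#N; water O; hydrogen chloride Cl (its chloride is held only by 2)
Why: Houben–Hoesch acylation, in which acetonitrile activated by HCl and ZnCl2 attacks C4 of the mirror-symmetric arene (equivalent to C6, ortho to one hydroxyl and para to the other, and far more activated than C5), so that only one regioisomer is to be expected, and the ketiminium salt 2 is then hydrolysed in boiling water without harm to the methyl ether.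

Step 2
Reactants: 3 2,4-dihydroxy-3-methoxyacetophenone; 4 benzyl bromide
Product: 5 4-benzyloxy-2-hydroxy-3-methoxyacetophenone
Conditions: 4 (1.0 equiv), K2CO3 (1.1 equiv), acetone, reflux
Reagents that add atoms: none
Why: Williamson ether synthesis made site-selective by the substrate, because the 2-OH is locked in a hydrogen bond to the acetyl oxygen and is hard to deprotonate with carbonate, whereas the 4-OH, para to the carbonyl, is the more acidic and freely accessible phenol and should take up the single equivalent of 4.

Step 3
Reactants: 5 4-benzyloxy-2-hydroxy-3-methoxyacetophenone; 6 4-methoxybenzaldehyde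
Product: 8 (E)-4'-benzyloxy-2'-hydroxy-3',4-dimethoxychalcone, via aldol adduct 7 (not isolated)
Conditions: KOH, EtOH–H2O, rt; then aq HCl
Reagents that add atoms: none
Why: Claisen–Schmidt condensation, in which the methyl ketone enolate of 5 adds to the non-enolisable aldehyde 6 to give aldol 7 and E1cB loss of water gives the fully conjugated enone with the sterically favoured E geometry, while the 2'-phenolate that exists in strong base keeps the chain open until acidification.

Step 4
Reactants: 8 (E)-4'-benzyloxy-2'-hydroxy-3',4-dimethoxychalcone
Product: 9 racemic 7-benzyloxy-8-methoxy-2-(4-methoxyphenyl)chroman-4-one (flavanone)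
Conditions: NaOAc, EtOH, reflux
Reagents that add atoms: none
Why: Intramolecular oxa-Michael addition (6-endo-trig) of the 2'-phenol to Cβ of the enone under weak-base catalysis, a well-known chalcone–flavanone isomerisation from which unchanged 8 can be separated and recycled; the new C2 stereocentre arises without any control, so 9 is racemic, which is of no consequence because C2 becomes sp2 again in step 5.

Step 5
Reactants: 9 racemic 7-benzyloxy-8-methoxy-2-(4-methoxyphenyl)chroman-4-one
Product: 12 7-benzyloxy-8-methoxy-3-(4-methoxyphenyl)chromen-4-one (isoflavone), via C3 iodane 10 (not isolated), via C2 oxocarbenium tosylate 11 (not isolated)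
Conditions: PhI(OH)OTs (1.2 equiv), MeCN, reflux
Reagents that add atoms: [hydroxy(tosyloxy)iodo]benzene (HTIB) Cc1ccc(cc1)S(=O)(=O)OI(O)c1ccccc1 (its atoms are carried only by 10 and 11; none stays in 12)
Why: Ketone 9 enolises towards C3, its only α-position, and the enol attacks iodine(III) from the ring face opposite to the C2 anisyl group, giving the trans α-iodanyl ketone 10. In the conformer with both substituents axial the C2–C1' bond lies antiperiplanar to the C3–I bond, so the anisyl ring bridges C2 and C3 as a phenonium ion while iodobenzene leaves, and the C3–C1' bond forms as the C2–C1' bond breaks. The positive charge is taken over by C2 as the O1-stabilised oxocarbenium ion 11, whose C3–H, now flanked by C4=O and the cation, is lost to tosylate to install the C2=C3 double bond of 12. The closest known reaction type is the iodine(III)- or thallium(III)-mediated oxidative 2,3-aryl migration of flavanones to isoflavones, the laboratory counterpart of the enzymatic aryl shift of isoflavonoid biosynthesis. No ring closes (the six-membered pyranone stays intact and only changes its substitution pattern) and no stereocentre is left, since C2 and C3 both end up sp2; the only stereochemical requirement, the trans relation in 10, is imposed by the C2 aryl group itself. The step needs migration to outrun C2–H loss to the 2-aryl chromenone, displacement of the iodane by tosylate and alcohol-triggered ring contraction, which should be secured by the para-methoxy group (high migratory aptitude), by O1 (stabilised C2 cation), by the alcohol-free, weakly nucleophilic solvent, and by a substrate without oxidisable alkene or free phenol, ring A being deactivated by C4=O.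

Step 6
Reactants: 12 7-benzyloxy-8-methoxy-3-(4-methoxyphenyl)chromen-4-one
Product: 13 7-hydroxy-8-methoxy-3-(4-methoxyphenyl)chromen-4-one
Conditions: H2 (1 atm), 10% Pd/C, EtOAc–THF, rt, stopped after uptake of 1 equiv H2
Reagents that add atoms: none
Why: Catalytic hydrogenolysis of an aryl benzyl ether, which under a hydrogen balloon in an aprotic solvent should be faster than saturation of the trisubstituted C2=C3 bond of the vinylogous ester, provided the uptake is followed and formate-based transfer hydrogenation, which is known to reduce isoflavones to isoflavanones, is avoided.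

Step 7
Reactants: 13 7-hydroxy-8-methoxy-3-(4-methoxyphenyl)chromen-4-one; 14 prenyl bromide (1-bromo-3-methylbut-2-ene)
Product: 15 8-methoxy-3-(4-methoxyphenyl)-7-(3-methylbut-2-enyloxy)chromen-4-one (target)
Conditions: 14 (1.2 equiv), K2CO3, acetone, reflux
Reagents that add atoms: none
Why: Williamson ether synthesis by SN2 attack on the primary allylic bromide, in which the 7-OH, acidified as a vinylogous carboxylic acid through C4=O, is fully deprotonated by carbonate, and the mild conditions favour O- over C-alkylation, leave the base-sensitive pyranone closed and stay well below the onset of an aromatic Claisen rearrangement.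

**Compound list**
1 | 2-methoxyresorcinol (2-methoxybenzene-1,3-diol) | COc1c(O)cccc1O | starting material
2 | 1-(2,4-dihydroxy-3-methoxyphenyl)ethan-1-iminium chloride | CC(=[NH2+])c1ccc(O)c(OC)c1O.[Cl-] | intermediate
3 | 2,4-dihydroxy-3-methoxyacetophenone | CC(=O)c1ccc(O)c(OC)c1O | intermediate
4 | benzyl bromide | BrCc1ccccc1 | starting material
5 | 4-benzyloxy-2-hydroxy-3-methoxyacetophenone | CC(=O)c1ccc(OCc2ccccc2)c(OC)c1O | intermediate
6 | 4-methoxybenzaldehyde | COc1ccc(C=O)cc1 | starting material
7 | 1-(4-benzyloxy-2-hydroxy-3-methoxyphenyl)-3-hydroxy-3-(4-methoxyphenyl)propan-1-one (racemic aldol adduct) | COc1ccc(C(O)CC(=O)c2ccc(OCc3ccccc3)c(OC)c2O)cc1 | intermediate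
8 | (E)-4'-benzyloxy-2'-hydroxy-3',4-dimethoxychalcone | COc1ccc(/C=C/C(=O)c2ccc(OCc3ccccc3)c(OC)c2O)cc1 | intermediate
9 | 7-benzyloxy-8-methoxy-2-(4-methoxyphenyl)chroman-4-one (racemic) | COc1ccc(C2CC(=O)c3ccc(OCc4ccccc4)c(OC)c3O2)cc1 | intermediate
10 | trans-7-benzyloxy-8-methoxy-2-(4-methoxyphenyl)-3-[phenyl(tosyloxy)-λ3-iodanyl]chroman-4-one (racemic; the 2S,3S enantiomer is drawn) | COc1ccc([C@@H]2Oc3c(OC)c(OCc4ccccc4)ccc3C(=O)[C@H]2I(c5ccccc5)OS(=O)(=O)c6ccc(C)cc6)cc1 | intermediate
11 | 7-benzyloxy-8-methoxy-3-(4-methoxyphenyl)-4-oxo-3,4-dihydrochromen-1-ium tosylate (racemic) | COc1ccc(C2C=[O+]c3c(OC)c(OCc4ccccc4)ccc3C2=O)cc1.Cc1ccc(cc1)S(=O)(=O)[O-] | intermediate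
12 | 7-benzyloxy-8-methoxy-3-(4-methoxyphenyl)chromen-4-one | COc1ccc(-c2coc3c(OC)c(OCc4ccccc4)ccc3c2=O)cc1 | intermediate
13 | 7-hydroxy-8-methoxy-3-(4-methoxyphenyl)chromen-4-one | COc1ccc(-c2coc3c(OC)c(O)ccc3c2=O)cc1 | intermediate
14 | prenyl bromide (1-bromo-3-methylbut-2-ene) | CC(C)=CCBr | starting material
15 | 8-methoxy-3-(4-methoxyphenyl)-7-(3-methylbut-2-enyloxy)chromen-4-one | COc1ccc(-c2coc3c(OC)c(OCC=C(C)C)ccc3c2=O)cc1 | target

**Step count**
Total step count: 7. Longest linear sequence: 7 steps (1 to 15). Compounds 4, 6 and 14 are bought and enter directly.

**Steps most likely to fail**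

Step 5. Collapse of the C3 iodane by proton loss across C2–C3, or by direct substitution with tosylate, may outrun the aryl shift. Iodine(III) may also attack the alkoxy-rich rings.

The fallback gives up the rearrangement and places ring B next to the future C4 from the start. It sets out from 1 and comes back at 13.
- Friedel–Crafts acylation of 1 with 4-methoxyphenylacetic acid in BF3·OEt2 (about 85 °C) should give the deoxybenzoin 1-(2,4-dihydroxy-3-methoxyphenyl)-2-(4-methoxyphenyl)ethan-1-one F1, again as the only regioisomer of the symmetric arene.
- One-carbon insertion at its activated methylene with DMF and MsCl in the same BF3·OEt2 medium (Vilsmeier-type formylation followed by closure through the chelated 2-OH) should give 13 directly.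
- No oxidation and no protecting group are needed.

Step 4. The ring closure is an equilibrium. The donor-substituted ring B lowers the electrophilicity of Cβ and stabilises the open enone, so conversion may stall and the ring may reopen during purification.

The fallback closes the heterocycle before ring B arrives and forms the C2–aryl bond irreversibly. It sets out from 5 and comes back at 9.
- Condensation of 5 with DMF dimethyl acetal should give the enaminone (E)-1-(4-benzyloxy-2-hydroxy-3-methoxyphenyl)-3-(dimethylamino)prop-2-en-1-one F2.
- Acid (HCl, CH2Cl2) should close it to 7-benzyloxy-8-methoxychromen-4-one F3.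
- Pd(II)/2,2'-bipyridine-catalysed conjugate addition of 4-methoxyphenylboronic acid in aqueous medium at about 60 °C, a known 1,4-addition of arylboronic acids to chromones, should give racemic 9.

Step 6. Saturation of C2=C3, and then reduction of C4=O, may compete with C–O hydrogenolysis once the catalyst is active enough to cleave the flanked benzyl ether.

The fallback removes the benzyl group before the C2=C3 bond exists and carries a non-reductively cleavable ester through the aryl shift. It sets out from 9 and comes back at 13.
- Hydrogenolysis of 9 (H2, Pd/C) should give racemic 7-hydroxy-8-methoxy-2-(4-methoxyphenyl)chroman-4-one F4.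
- Acetylation (Ac2O, pyridine, rt) should give racemic 8-methoxy-2-(4-methoxyphenyl)-4-oxochroman-7-yl acetate F5.
- The HTIB-mediated aryl migration under the conditions of step 5 should give 8-methoxy-3-(4-methoxyphenyl)-4-oxochromen-7-yl acetate F6.
- Carbonate-catalysed methanolysis at rt should release 13.

**Further compounds**
F1 | step 5 | 1-(2,4-dihydroxy-3-methoxyphenyl)-2-(4-methoxyphenyl)ethan-1-one | COc1ccc(CC(=O)c2ccc(O)c(OC)c2O)cc1
F2 | step 4 | (E)-1-(4-benzyloxy-2-hydroxy-3-methoxyphenyl)-3-(dimethylamino)prop-2-en-1-one | CN(C)/C=C/C(=O)c1ccc(OCc2ccccc2)c(OC)c1O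
F3 | step 4 | 7-benzyloxy-8-methoxychromen-4-one | COc1c(OCc2ccccc2)ccc2c(=O)ccoc12
F4 | step 6 | 7-hydroxy-8-methoxy-2-(4-methoxyphenyl)chroman-4-one (racemic) | COc1ccc(C2CC(=O)c3ccc(O)c(OC)c3O2)cc1
F5 | step 6 | 8-methoxy-2-(4-methoxyphenyl)-4-oxochroman-7-yl acetate (racemic) | COc1ccc(C2CC(=O)c3ccc(OC(C)=O)c(OC)c3O2)cc1
F6 | step 6 | 8-methoxy-3-(4-methoxyphenyl)-4-oxochromen-7-yl acetate | COc1ccc(-c2coc3c(OC)c(OC(C)=O)ccc3c2=O)cc1
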